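**Retrosynthetic overview**
- Licoricidin is reached by global MOM removal from its tri-MOM ether.
- The protected isoflavan comes from a 2,3-trans-flavan-3-ol by a stereospecific 1,2-aryl shift (C2→C3) with hydride capture of the C2 oxocarbenium ion; this step creates the isoflavan skeleton and C3.
- The flavan-3-ol comes from acid-mediated pyran closure of a 1,3-diarylpropane-1,2-diol, itself made from an A-ring α-hydroxy ester and the lithiated B-ring arene.
- The α-hydroxy ester comes from an A-ring aryl bromide and methyl (R)-glycidate (source of chirality); both arenes come from resorcinol bis-MOM ether (B ring: lithiation/prenylation; A ring: C–H borylation/oxidation, ortho-dibromination, O-methylation, two Br–Li exchanges).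
- Ring order: rings A and B are bought as resorcinol; ring C is closed in step 9 as a flavan and rearranged to the isoflavan in step 10.

Assumption: the target SMILES is read as (3R)-licoricidin; MOMCl, MeI, NBS, B2pin2 and the like are treated as reagents.

**Route**

Step 1
Reactants: 1 resorcinol (benzene-1,3-diol)
Product: 2 1,3-bis(methoxymethoxy)benzene
Conditions: NaH (2.4 equiv), DMF, 0 °C; MOMCl (2.4 equiv), 0 °C → rt
Reagents that add atoms: chloromethyl methyl ether (MOMCl), COCCl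
Why: Williamson-type O-alkylation of both phenoxides (MOM protection); the MOM groups later serve as ortho-directing groups.

Step 2
Reactants: 2 1,3-bis(methoxymethoxy)benzene; 3 prenyl bromide (1-bromo-3-methylbut-2-ene)
Product: 5 1,3-bis(methoxymethoxy)-2-(3-methylbut-2-en-1-yl)benzene, via 2,6-bis(methoxymethoxy)phenyllithium 4 (not isolated)
Conditions: n-BuLi (1.1 equiv), THF, 0 °C → rt; CuI (10 mol%), 3, −78 °C → rt
Reagents that add atoms: n-butyllithium, [Li]CCCC (Li of 4 only)
Why: Directed ortho-metalation at the position flanked by both OMOM groups, then Cu-catalysed SN2 allylation with prenyl bromide.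

Step 3
Reactants: 2 1,3-bis(methoxymethoxy)benzene
Product: 7 3,5-bis(methoxymethoxy)phenol, via pinacol 3,5-bis(methoxymethoxy)phenylboronate 6 (not isolated)
Conditions: [Ir(OMe)(cod)]2 (1 mol%), dtbpy (2 mol%), B2pin2 (1.0 equiv), THF, 80 °C; then 30% H2O2, aq. NaOH, 0 °C → rt
Reagents that add atoms: bis(pinacolato)diboron, CC1(C)OB(OC1(C)C)B1OC(C)(C)C(C)(C)O1 (boryl group of 6 only); hydrogen peroxide, OO (phenol oxygen of 7)
Why: Sterically controlled Ir-catalysed aromatic C–H borylation reaches only C5 (the one C–H without an ortho substituent), and C–B oxidation gives the phenol.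

Step 4
Reactants: 7 3,5-bis(methoxymethoxy)phenol
Product: 8 2,6-dibromo-3,5-bis(methoxymethoxy)phenol
Conditions: NBS (2.05 equiv), i-Pr2NH (10 mol%), CH2Cl2, −20 → 0 °C
Reagents that add atoms: N-bromosuccinimide, O=C1CCC(=O)N1Br
Why: Amine-catalysed ortho-selective electrophilic bromination of a phenol (the phenol-bound N-bromoamine delivers bromine to both positions next to OH), while the para position sits between two OMOM groups.

Step 5
Reactants: 8 2,6-dibromo-3,5-bis(methoxymethoxy)phenol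
Product: 9 1,3-dibromo-2-methoxy-4,6-bis(methoxymethoxy)benzene
Conditions: MeI (1.5 equiv), K2CO3, DMF, rt
Reagents that add atoms: iodomethane, CI
Why: Williamson O-methylation of the acidic 2,6-dibromophenol installs the future 5-OMe before any carbon substituent is attached.

Step 6
Reactants: 9 1,3-dibromo-2-methoxy-4,6-bis(methoxymethoxy)benzene; 3 prenyl bromide
Product: 11 1-bromo-2-methoxy-4,6-bis(methoxymethoxy)-3-(3-methylbut-2-en-1-yl)benzene, via 3-bromo-2-methoxy-4,6-bis(methoxymethoxy)phenyllithium 10 (not isolated)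
Conditions: n-BuLi (1.0 equiv), THF, −78 °C; CuBr·SMe2 (10 mol%), 3, −78 → 0 °C
Reagents that add atoms: n-butyllithium, [Li]CCCC (Li of 10 only)
Why: Bromine–lithium exchange on one of two equivalent bromides (a second exchange on an aryllithium is slow), then Cu-catalysed SN2 prenylation.

Step 7
Reactants: 11 1-bromo-2-methoxy-4,6-bis(methoxymethoxy)-3-(3-methylbut-2-en-1-yl)benzene; 12 methyl (R)-glycidate (methyl (2R)-oxirane-2-carboxylate)
Product: 15 methyl (2R)-2-hydroxy-3-[2-methoxy-4,6-bis(methoxymethoxy)-3-(3-methylbut-2-en-1-yl)phenyl]propanoate, via aryllithium 13 (not isolated), via arylmagnesium bromide 14 (not isolated)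
Conditions: n-BuLi (1.05 equiv), THF, −78 °C; MgBr2·OEt2 (1.1 equiv), −78 → −40 °C; CuI (10 mol%), 12, −40 → −20 °C; aq. NH4Cl
Reagents that add atoms: n-butyllithium, [Li]CCCC (Li of 13 only); magnesium bromide, Br[Mg]Br (MgBr of 14 only)
Why: Br–Li exchange, transmetalation and Cu-catalysed SN2 opening of the glycidate at its unsubstituted carbon; the stereocentre of 12 is not touched and becomes the (R)-carbinol that is the future C3.

Step 8
Reactants: 15 the (2R)-α-hydroxy ester; 5 1,3-bis(methoxymethoxy)-2-(3-methylbut-2-en-1-yl)benzene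
Product: 18 (1RS,2R)-1-[2,4-bis(methoxymethoxy)-3-(3-methylbut-2-en-1-yl)phenyl]-3-[2-methoxy-4,6-bis(methoxymethoxy)-3-(3-methylbut-2-en-1-yl)phenyl]propane-1,2-diol, via B-ring aryllithium 16 (not isolated), via α-hydroxy aldehyde 17 (not isolated)
Conditions: DIBAL-H (2.2 equiv), CH2Cl2, −78 °C; then 16 [from 5 (3 equiv), n-BuLi, TMEDA, THF, 0 °C], −78 → −30 °C; aq. Rochelle salt
Reagents that add atoms: n-butyllithium, [Li]CCCC (Li of 16 only)
Why: Low-temperature DIBAL half-reduction (aluminium-bound hemiacetal of 17) followed by in situ 1,2-addition of the aryllithium made by directed ortho-metalation of 5; the new benzylic carbinol may be either epimer because it is ionised in step 9, and the (R)-centre is untouched.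

Step 9
Reactants: 18 the (1RS,2R)-diol
Product: 19 (2S,3R)-2-[2,4-bis(methoxymethoxy)-3-(3-methylbut-2-en-1-yl)phenyl]-5-methoxy-7-(methoxymethoxy)-6-(3-methylbut-2-en-1-yl)-3,4-dihydro-2H-chromen-3-ol (2,3-trans)
Conditions: CSA (10 mol%), CH2Cl2–MeOH (9:1), 0 °C → rt
Reagents that add atoms: none
Why: Acid-catalysed SN1 ring closure of a 1,3-diarylpropane-1,2-diol to a flavan-3-ol, in which the 2,4-dialkoxybenzylic cation is captured by the MOM-ether oxygen ortho to the chain with loss of that MOM group; reversible C2–O ionisation funnels to the 2,3-trans isomer (C2 set under thermodynamic control, C3 retained).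

Step 10
Reactants: 19 the (2S,3R)-flavan-3-ol
Product: 22 (3R)-3-[2,4-bis(methoxymethoxy)-3-(3-methylbut-2-en-1-yl)phenyl]-5-methoxy-7-(methoxymethoxy)-6-(3-methylbut-2-en-1-yl)-3,4-dihydro-2H-chromene, via flavan-3-yl triflate 20 (not isolated), via C2-oxocarbenium triflate 21 (not isolated)
Conditions: Tf2O (1.2 equiv), 2,6-di-tert-butyl-4-methylpyridine (2.5 equiv), CH2Cl2, −78 °C; Et3SiH (5 equiv), −78 → −20 °C; aq. NaHCO3
Reagents that add atoms: trifluoromethanesulfonic anhydride, O=S(=O)(OS(=O)(=O)C(F)(F)F)C(F)(F)F (triflate of 20 and 21 only)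
Why: Proposed new method: a triflate-triggered semipinacol-type 1,2-aryl shift with hydride termination, in which the electron-rich aryl group at C2 of the trans-diaxial half-chair lies antiperiplanar to the C3–OTf bond and migrates to C3 with inversion (phenonium-like transition state assisted by the O1 lone pair), and the resulting cyclic oxocarbenium ion 21 is reduced at C2 by Et3SiH, so the (3R)-carbinol is converted stereospecifically into the (3R)-aryl centre of the isoflavan; the closest known reactions are the solvolytic aryl migration of 2,3-trans-flavan-3-yl sulfonates to 2-alkoxyisoflavans and the stereospecific 1,2-aryl shift of α-sulfonyloxy acetals, whereas the one-pot triflation/migration/silane reduction giving an isoflavan directly has not been shown.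

Step 11
Reactants: 22 the tri-MOM isoflavan
Product: 23 licoricidin, 4-[(3R)-7-hydroxy-5-methoxy-6-(3-methylbut-2-en-1-yl)-3,4-dihydro-2H-chromen-3-yl]-2-(3-methylbut-2-en-1-yl)benzene-1,3-diol
Conditions: conc. HCl (cat.), MeOH, rt → 40 °C
Reagents that add atoms: none
Why: Acid-catalysed acetal exchange cleaves the three aryl MOM ethers under conditions mild enough to leave the prenyl groups and the non-epimerisable C3 untouched.

**Compound list**
1 | resorcinol (benzene-1,3-diol) | Oc1cccc(O)c1 | starting material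
2 | 1,3-bis(methoxymethoxy)benzene | COCOc1cccc(OCOC)c1 | intermediate
3 | prenyl bromide (1-bromo-3-methylbut-2-ene) | CC(C)=CCBr | starting material
4 | [2,6-bis(methoxymethoxy)phenyl]lithium | [Li]c1c(OCOC)cccc1OCOC | intermediate
5 | 1,3-bis(methoxymethoxy)-2-(3-methylbut-2-en-1-yl)benzene | COCOc1cccc(OCOC)c1CC=C(C)C | intermediate
6 | 2-[3,5-bis(methoxymethoxy)phenyl]-4,4,5,5-tetramethyl-1,3,2-dioxaborolane | COCOc1cc(OCOC)cc(B2OC(C)(C)C(C)(C)O2)c1 | intermediate
7 | 3,5-bis(methoxymethoxy)phenol | COCOc1cc(O)cc(OCOC)c1 | intermediate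
8 | 2,6-dibromo-3,5-bis(methoxymethoxy)phenol | COCOc1cc(OCOC)c(Br)c(O)c1Br | intermediate
9 | 1,3-dibromo-2-methoxy-4,6-bis(methoxymethoxy)benzene | COCOc1cc(OCOC)c(Br)c(OC)c1Br | intermediate
10 | [3-bromo-2-methoxy-4,6-bis(methoxymethoxy)phenyl]lithium | [Li]c1c(OCOC)cc(OCOC)c(Br)c1OC | intermediate
11 | 1-bromo-2-methoxy-4,6-bis(methoxymethoxy)-3-(3-methylbut-2-en-1-yl)benzene | COCOc1cc(OCOC)c(CC=C(C)C)c(OC)c1Br | intermediate
12 | methyl (R)-glycidate (methyl (2R)-oxirane-2-carboxylate) | COC(=O)[C@H]1CO1 | starting material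
13 | [2-methoxy-4,6-bis(methoxymethoxy)-3-(3-methylbut-2-en-1-yl)phenyl]lithium | [Li]c1c(OCOC)cc(OCOC)c(CC=C(C)C)c1OC | intermediate
14 | bromo[2-methoxy-4,6-bis(methoxymethoxy)-3-(3-methylbut-2-en-1-yl)phenyl]magnesium | Br[Mg]c1c(OCOC)cc(OCOC)c(CC=C(C)C)c1OC | intermediate
15 | methyl (2R)-2-hydroxy-3-[2-methoxy-4,6-bis(methoxymethoxy)-3-(3-methylbut-2-en-1-yl)phenyl]propanoate | COC(=O)[C@H](O)Cc1c(OCOC)cc(OCOC)c(CC=C(C)C)c1OC | intermediate
16 | [2,4-bis(methoxymethoxy)-3-(3-methylbut-2-en-1-yl)phenyl]lithium | [Li]c1ccc(OCOC)c(CC=C(C)C)c1OCOC | intermediate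
17 | (2R)-2-hydroxy-3-[2-methoxy-4,6-bis(methoxymethoxy)-3-(3-methylbut-2-en-1-yl)phenyl]propanal (present as its aluminium hemiacetal) | O=C[C@H](O)Cc1c(OCOC)cc(OCOC)c(CC=C(C)C)c1OC | intermediate
18 | (1RS,2R)-1-[2,4-bis(methoxymethoxy)-3-(3-methylbut-2-en-1-yl)phenyl]-3-[2-methoxy-4,6-bis(methoxymethoxy)-3-(3-methylbut-2-en-1-yl)phenyl]propane-1,2-diol | OC(c1ccc(OCOC)c(CC=C(C)C)c1OCOC)[C@H](O)Cc1c(OCOC)cc(OCOC)c(CC=C(C)C)c1OC | intermediate
19 | (2S,3R)-2-[2,4-bis(methoxymethoxy)-3-(3-methylbut-2-en-1-yl)phenyl]-5-methoxy-7-(methoxymethoxy)-6-(3-methylbut-2-en-1-yl)-3,4-dihydro-2H-chromen-3-ol | O[C@@H]1Cc2c(OC)c(CC=C(C)C)c(OCOC)cc2O[C@H]1c1ccc(OCOC)c(CC=C(C)C)c1OCOC | intermediate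
20 | (2S,3R)-2-[2,4-bis(methoxymethoxy)-3-(3-methylbut-2-en-1-yl)phenyl]-5-methoxy-7-(methoxymethoxy)-6-(3-methylbut-2-en-1-yl)-3,4-dihydro-2H-chromen-3-yl trifluoromethanesulfonate | FC(F)(F)S(=O)(=O)O[C@@H]1Cc2c(OC)c(CC=C(C)C)c(OCOC)cc2O[C@H]1c1ccc(OCOC)c(CC=C(C)C)c1OCOC | intermediate
21 | (3R)-3-[2,4-bis(methoxymethoxy)-3-(3-methylbut-2-en-1-yl)phenyl]-5-methoxy-7-(methoxymethoxy)-6-(3-methylbut-2-en-1-yl)-3,4-dihydrochromenylium trifluoromethanesulfonate | COc1c(CC=C(C)C)c(OCOC)cc2c1C[C@H](c1ccc(OCOC)c(CC=C(C)C)c1OCOC)C=[O+]2.[O-]S(=O)(=O)C(F)(F)F | intermediate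
22 | (3R)-3-[2,4-bis(methoxymethoxy)-3-(3-methylbut-2-en-1-yl)phenyl]-5-methoxy-7-(methoxymethoxy)-6-(3-methylbut-2-en-1-yl)-3,4-dihydro-2H-chromene | COc1c(CC=C(C)C)c(OCOC)cc2c1C[C@H](c1ccc(OCOC)c(CC=C(C)C)c1OCOC)CO2 | intermediate
23 | licoricidin, 4-[(3R)-7-hydroxy-5-methoxy-6-(3-methylbut-2-en-1-yl)-3,4-dihydro-2H-chromen-3-yl]-2-(3-methylbut-2-en-1-yl)benzene-1,3-diol | COc1c(CC=C(C)C)c(O)cc2c1C[C@H](c1ccc(O)c(CC=C(C)C)c1O)CO2 | target

**Step count**
Total steps: 11. Longest linear sequence: 10 steps (steps 1, 3, 4, 5, 6, 7, 8, 9, 10, 11 from resorcinol).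

**Steps most likely to fail**

Step 10 (the proposed new step). Risks are O1 participation from the diequatorial conformer (ring contraction to a 2-benzyl-dihydrobenzofuran), elimination to flavenes, and loss of MOM groups to the silyl triflate formed. The fallback uses known chemistry, sets out from 19 and comes back at 22. Compound 19 is mesylated (MsCl, Et3N, CH2Cl2, 0 °C) to (2S,3R)-2-[2,4-bis(methoxymethoxy)-3-(3-methylbut-2-en-1-yl)phenyl]-5-methoxy-7-(methoxymethoxy)-6-(3-methylbut-2-en-1-yl)-3,4-dihydro-2H-chromen-3-yl methanesulfonate F7. This is solvolysed in ethanol buffered with 2,6-lutidine at 70 °C, the classical solvolytic aryl migration of 2,3-trans-flavan-3-yl sulfonates, to (3R)-2-ethoxy-3-[2,4-bis(methoxymethoxy)-3-(3-methylbut-2-en-1-yl)phenyl]-5-methoxy-7-(methoxymethoxy)-6-(3-methylbut-2-en-1-yl)-3,4-dihydro-2H-chromene F8 (mixture at C2). The isolated acetal is then reduced by standard ionic hydrogenation (Et3SiH, BF3·OEt2, CH2Cl2, −78 °C) to 22. This replaces the one-pot triflate cascade by two isolable intermediates, with solvent capture of the oxocarbenium ion and a separate reduction.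

Step 8. Risks are over-reduction of the ester, poor turnover of the aluminium hemiacetal and waste of the lithiated B ring. The fallback sets out from 15 and comes back at 18. Compound 15 is converted with MeNH(OMe)·HCl and i-PrMgCl (THF, −20 °C) into (2R)-2-hydroxy-N-methoxy-N-methyl-3-[2-methoxy-4,6-bis(methoxymethoxy)-3-(3-methylbut-2-en-1-yl)phenyl]propanamide F5. Addition of aryllithium 16 (THF, −78 °C) gives (2R)-1-[2,4-bis(methoxymethoxy)-3-(3-methylbut-2-en-1-yl)phenyl]-2-hydroxy-3-[2-methoxy-4,6-bis(methoxymethoxy)-3-(3-methylbut-2-en-1-yl)phenyl]propan-1-one F6. NaBH4 in MeOH at 0 °C then gives diol 18; either carbinol epimer is usable.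

Step 4. Risks are para-bromination between the two OMOM groups and over-bromination of the phloroglucinol-type ring. The fallback sets out from 1 and comes back at 8, introducing the oxygen last between two bromines instead of the bromines next to the oxygen. Resorcinol is brominated (2 equiv Br2, CHCl3/AcOH, 0 °C) to 4,6-dibromobenzene-1,3-diol F1, which is protected (NaH, MOMCl, DMF) as 1,5-dibromo-2,4-bis(methoxymethoxy)benzene F2. The C–H between the two bromines is deprotonated with LDA (THF, −78 °C) to [2,6-dibromo-3,5-bis(methoxymethoxy)phenyl]lithium F3, trapped with B(OMe)3 as dimethyl [2,6-dibromo-3,5-bis(methoxymethoxy)phenyl]boronate F4, and oxidised (H2O2, aq. NaOH) to 8.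

Further compounds
F1 | step 4 | 4,6-dibromobenzene-1,3-diol | Oc1cc(O)c(Br)cc1Br
F2 | step 4 | 1,5-dibromo-2,4-bis(methoxymethoxy)benzene | COCOc1cc(OCOC)c(Br)cc1Br
F3 | step 4 | [2,6-dibromo-3,5-bis(methoxymethoxy)phenyl]lithium | [Li]c1c(Br)c(OCOC)cc(OCOC)c1Br
F4 | step 4 | dimethyl [2,6-dibromo-3,5-bis(methoxymethoxy)phenyl]boronate | COB(OC)c1c(Br)c(OCOC)cc(OCOC)c1Br
F5 | step 8 | (2R)-2-hydroxy-N-methoxy-N-methyl-3-[2-methoxy-4,6-bis(methoxymethoxy)-3-(3-methylbut-2-en-1-yl)phenyl]propanamide | CON(C)C(=O)[C@H](O)Cc1c(OCOC)cc(OCOC)c(CC=C(C)C)c1OC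
F6 | step 8 | (2R)-1-[2,4-bis(methoxymethoxy)-3-(3-methylbut-2-en-1-yl)phenyl]-2-hydroxy-3-[2-methoxy-4,6-bis(methoxymethoxy)-3-(3-methylbut-2-en-1-yl)phenyl]propan-1-one | O=C(c1ccc(OCOC)c(CC=C(C)C)c1OCOC)[C@H](O)Cc1c(OCOC)cc(OCOC)c(CC=C(C)C)c1OC
F7 | step 10 | (2S,3R)-2-[2,4-bis(methoxymethoxy)-3-(3-methylbut-2-en-1-yl)phenyl]-5-methoxy-7-(methoxymethoxy)-6-(3-methylbut-2-en-1-yl)-3,4-dihydro-2H-chromen-3-yl methanesulfonate | CS(=O)(=O)O[C@@H]1Cc2c(OC)c(CC=C(C)C)c(OCOC)cc2O[C@H]1c1ccc(OCOC)c(CC=C(C)C)c1OCOC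
F8 | step 10 | (3R)-2-ethoxy-3-[2,4-bis(methoxymethoxy)-3-(3-methylbut-2-en-1-yl)phenyl]-5-methoxy-7-(methoxymethoxy)-6-(3-methylbut-2-en-1-yl)-3,4-dihydro-2H-chromene | COc1c(CC=C(C)C)c(OCOC)cc2c1C[C@H](c1ccc(OCOC)c(CC=C(C)C)c1OCOC)C(OCC)O2
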